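**Strategy.** The route rests on cutting the C13–C14 bond (iridal numbering), the allylic CH2–CH= bond that ties the C12–C13 ethylene bridge on the quaternary cyclohexane carbon C11 to the (14E)-trisubstituted C14=C15 alkene. A vinyl group on C11 is a latent C13 nucleophile: 9-BBN hydroboration and in situ B-alkyl Suzuki–Miyaura coupling with an (E)-vinyl iodide join a sixteen-carbon ring fragment and a fourteen-carbon side chain in one operation, with retention of alkene geometry. The precursors are cyclohexane 13, which already carries the three ring stereocentres, the (Z)-tetrasubstituted acrylate and the C11 vinyl group, and the silyl-protected (16R)-vinyl iodide 23.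

Key step: step 15

Remark: iridal numbering is used in the Why lines (C1 = CHO, C2 = its α-carbon, C3–C5 = hydroxypropyl chain, C6–C11 = ring, C7 = alkylidene carbon, C10 = ring carbinol, C11 = quaternary carbon, C12–C24 = side chain, C16 = secondary carbinol); TBDPS = tert-butyldiphenylsilyl, TBS = tert-butyldimethylsilyl.

Assumption: the chiral copper–carbene catalyst of step 2 is used as the enantiomer that gives (6S)-5; its sense of induction on this γ-ketal enone is taken by analogy with 2-methylcyclohex-2-enone.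

Assumption: compounds 1, 10, 14, 18 and (3-bromopropoxy)(tert-butyl)diphenylsilane are taken as commercial.

**Ring fragment**

Step 1
Reactants: 1 7-methyl-1,4-dioxaspiro[4.5]decan-8-one (racemic)
Product: 3 7-methyl-1,4-dioxaspiro[4.5]dec-6-en-8-one, via silyl enol ether 2 (not isolated)
Conditions: TMSOTf, Et3N, CH2Cl2, 0 °C to rt; then Pd(OAc)2 (10 mol %), O2 (1 atm), DMSO, 40 °C
Reagents that add atoms: none
Why: Saegusa–Ito oxidation: equilibrating silylation should give the more substituted (C10=C11) silyl enol ether, and palladation with β-hydride elimination then places the double bond at C11=C6 next to the methyl group.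

Step 2
Reactants: 3 7-methyl-1,4-dioxaspiro[4.5]dec-6-en-8-one
Product: 5 (6S,7R)-6-[3-(tert-butyldiphenylsilyloxy)propyl]-7-(1-hydroxyethyl)-7-methyl-1,4-dioxaspiro[4.5]decan-8-one (both carbinol epimers), via magnesium enolate 4 (not isolated)
Conditions: TBDPSO(CH2)3MgBr (from the bromide and Mg, Et2O), Cu(OTf)2 (5 mol %), chiral imidazolinium salt (N-heterocyclic carbene precursor, 7 mol %), Et2O, −30 °C; then MeCHO, −78 °C; aq. NH4Cl
Reagents that add atoms: [3-(tert-butyldiphenylsilyloxy)propyl]magnesium bromide, CC(C)(C)[Si](OCCC[Mg]Br)(c1ccccc1)c1ccccc1; acetaldehyde, CC=O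
Why: Copper-catalysed asymmetric conjugate addition in which the chiral copper–carbene complex delivers the alkyl group to one face of the β-carbon (sets C6), followed by aldol trapping of the regiodefined magnesium enolate by acetaldehyde on the face anti to the new C6 chain (sets quaternary C11 trans to it).

Step 3
Reactants: 5 (6S,7R)-6-[3-(tert-butyldiphenylsilyloxy)propyl]-7-(1-hydroxyethyl)-7-methyl-1,4-dioxaspiro[4.5]decan-8-one
Product: 6 (6S,7S)-6-[3-(tert-butyldiphenylsilyloxy)propyl]-7-ethenyl-7-methyl-1,4-dioxaspiro[4.5]decan-8-one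
Conditions: Martin sulfurane (Ph2S[OC(CF3)2Ph]2), CH2Cl2, 0 °C to rt
Reagents that add atoms: none
Why: Martin sulfurane dehydration (E2 from the alkoxysulfonium): the quaternary neighbour C11 carries no hydrogen, so only the methyl group can lose a proton and the terminal C12=C13 vinyl group should form from both carbinol epimers.

Step 4
Reactants: 6 (6S,7S)-6-[3-(tert-butyldiphenylsilyloxy)propyl]-7-ethenyl-7-methyl-1,4-dioxaspiro[4.5]decan-8-one
Product: 8 (2S,3S,4S)-2-[3-(tert-butyldiphenylsilyloxy)propyl]-3-ethenyl-4-hydroxy-3,4-dimethylcyclohexan-1-one, via tertiary alcohol ketal 7 (not isolated)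
Conditions: MeLi, CeCl3, THF, −78 °C; then 1 M aq. HCl, THF, 0 °C to rt (short contact)
Reagents that add atoms: methyllithium, C[Li]; water, O
Why: Organocerium 1,2-addition followed by acetal hydrolysis: the weakly basic MeCeCl2 should add without enolisation along the axial trajectory anti to the axial C11 methyl of the chair that keeps the C6 chain and the vinyl group equatorial (new methyl cis to vinyl, C10 hydroxyl cis to the C11 methyl), and brief dilute acid then frees the C7 ketone without cleaving the TBDPS ether or epimerising C6.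

Step 5
Reactants: 8 (2S,3S,4S)-2-[3-(tert-butyldiphenylsilyloxy)propyl]-3-ethenyl-4-hydroxy-3,4-dimethylcyclohexan-1-one
Product: 9 (4S,5S,6S)-6-[3-(tert-butyldiphenylsilyloxy)propyl]-5-ethenyl-4-hydroxy-4,5-dimethylcyclohex-1-en-1-yl trifluoromethanesulfonate
Conditions: LiN(i-Pr)2 (2.3 equiv), THF, −78 °C; then N-(5-chloro-2-pyridyl)bis(trifluoromethanesulfonimide), −78 to 0 °C
Reagents that add atoms: N-(5-chloro-2-pyridyl)bis(trifluoromethanesulfonimide), O=S(=O)(N(c1ccc(Cl)cn1)S(=O)(=O)C(F)(F)F)C(F)(F)F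
Why: Kinetic enolate O-triflation: after deprotonation of the hydroxyl, the second equivalent of amide should remove a proton from the unhindered C8 methylene and not from the congested C6 methine, and the triflimide traps this enolate while the hindered tertiary alkoxide stays inert at low temperature.

Step 6
Reactants: 10 methyl prop-2-ynoate (methyl propiolate)
Product: 11 methyl 2-(tributylstannyl)prop-2-enoate
Conditions: Bu3SnH, Pd(PPh3)4 (2 mol %), THF, 0 °C to rt
Reagents that add atoms: tributyltin hydride, CCCC[SnH](CCCC)CCCC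
Why: Palladium-catalysed syn-hydrostannation of a propiolate, which places tin on the α-carbon.

Step 7
Reactants: 9 (4S,5S,6S)-6-[3-(tert-butyldiphenylsilyloxy)propyl]-5-ethenyl-4-hydroxy-4,5-dimethylcyclohex-1-en-1-yl trifluoromethanesulfonate; 11 methyl 2-(tributylstannyl)prop-2-enoate
Product: 12 methyl 2-[(4S,5S,6R)-6-[3-(tert-butyldiphenylsilyloxy)propyl]-5-ethenyl-4-hydroxy-4,5-dimethylcyclohex-1-en-1-yl]prop-2-enoate
Conditions: Pd(PPh3)4 (10 mol %), CuI (20 mol %), CsF, DMF, 45 °C
Reagents that add atoms: none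
Why: Stille cross-coupling (copper- and fluoride-assisted) of the enol triflate with the α-stannyl acrylate should give the cross-conjugated C8=C7–C2=C1 diene without touching a stereocentre; the diene is used at once because it can dimerise.

Step 8
Reactants: 12 methyl 2-[(4S,5S,6R)-6-[3-(tert-butyldiphenylsilyloxy)propyl]-5-ethenyl-4-hydroxy-4,5-dimethylcyclohex-1-en-1-yl]prop-2-enoate
Product: 13 methyl (2Z)-2-[(2R,3S,4S)-2-[3-(tert-butyldiphenylsilyloxy)propyl]-3-ethenyl-4-hydroxy-3,4-dimethylcyclohexylidene]propanoate (ring fragment)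
Conditions: (naphthalene)Cr(CO)3 (20 mol %), H2 (50 atm), acetone, rt
Reagents that add atoms: none
Why: (Arene)Cr(CO)3-catalysed 1,4-hydrogenation: H2 adds to the two termini of the η4-bound s-cis diene, so the new methyl ends cis to C8 and the ester cis to C6, which should give the (Z)-tetrasubstituted C7=C2 alkene stereospecifically while the isolated vinyl group is not reduced.

**Side-chain fragment**

Step 9
Reactants: 14 prop-2-yn-1-ol (propargyl alcohol)
Product: 16 (2E)-3-iodo-2-methylprop-2-en-1-ol, via alkenylalane 15 (not isolated)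
Conditions: AlMe3 (3 equiv), Cp2ZrCl2 (25 mol %), CH2Cl2, 0 °C to rt; then I2, THF, −30 to 0 °C; aq. K2CO3
Reagents that add atoms: trimethylaluminium, C[Al](C)C; iodine, II
Why: Zirconium-catalysed carboalumination (Negishi) adds methyl and aluminium syn with aluminium at the terminus, and iodinolysis with retention should give the (E)-iodide.

Step 10
Reactants: 16 (2E)-3-iodo-2-methylprop-2-en-1-ol
Product: 17 (2E)-3-iodo-2-methylprop-2-enal
Conditions: MnO2 (activated), CH2Cl2, rt
Reagents that add atoms: none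
Why: MnO2 oxidation of a primary allylic alcohol stops at the enal and leaves the C–I bond and the alkene geometry intact.

Step 11
Reactants: 17 (2E)-3-iodo-2-methylprop-2-enal; 18 (2E)-1-chloro-3,7-dimethylocta-2,6-diene (geranyl chloride)
Product: 20 (1E,5E)-1-iodo-2,6,10-trimethylundeca-1,5,9-trien-3-ol (racemic), via geranylbarium chloride 19 (not isolated)
Conditions: BaI2, lithium biphenylide (2 equiv), THF, rt; 18, −78 °C; then 17, −78 °C; aq. NH4Cl
Reagents that add atoms: none
Why: Allylbarium α-allylation: the geranylbarium reagent formed from active barium should react at its unsubstituted α-carbon with retention of the (E)-geometry and add 1,2 to the enal, giving the linear homoallylic alcohol.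

Step 12
Reactants: 20 (1E,5E)-1-iodo-2,6,10-trimethylundeca-1,5,9-trien-3-ol
Product: 21 (1E,5E)-1-iodo-2,6,10-trimethylundeca-1,5,9-trien-3-one
Conditions: Dess–Martin periodinane, NaHCO3, CH2Cl2, 0 °C
Reagents that add atoms: none
Why: Buffered Dess–Martin oxidation should give the enone without moving the skipped C18=C19 alkene into conjugation.

Step 13
Reactants: 21 (1E,5E)-1-iodo-2,6,10-trimethylundeca-1,5,9-trien-3-one
Product: 22 (3R,1E,5E)-1-iodo-2,6,10-trimethylundeca-1,5,9-trien-3-ol
Conditions: (S)-2-methyl-CBS-oxazaborolidine (20 mol %), catecholborane, toluene, −78 °C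
Reagents that add atoms: none
Why: CBS reduction: the α-methyl-β-iodovinyl group acts as the large substituent and the CH2 group as the small one, so the (S)-oxazaborolidine–borane complex should deliver hydride to the face that gives the (R)-carbinol (C16).

Step 14
Reactants: 22 (3R,1E,5E)-1-iodo-2,6,10-trimethylundeca-1,5,9-trien-3-ol
Product: 23 tert-butyl{[(3R,1E,5E)-1-iodo-2,6,10-trimethylundeca-1,5,9-trien-3-yl]oxy}dimethylsilane (side-chain fragment)
Conditions: TBSCl, imidazole, DMF, rt
Reagents that add atoms: tert-butyldimethylsilyl chloride, CC(C)(C)[Si](C)(C)Cl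
Why: Silylation of the secondary allylic alcohol protects C16 through the coupling and the later reduction and oxidation.

**Union and completion**

Step 15
Reactants: 13 methyl (2Z)-2-[(2R,3S,4S)-2-[3-(tert-butyldiphenylsilyloxy)propyl]-3-ethenyl-4-hydroxy-3,4-dimethylcyclohexylidene]propanoate; 23 tert-butyl{[(3R,1E,5E)-1-iodo-2,6,10-trimethylundeca-1,5,9-trien-3-yl]oxy}dimethylsilane
Product: 25 methyl (2Z)-2-[(2R,3S,4S)-3-[(3E,5R,7E)-5-(tert-butyldimethylsilyloxy)-4,8,12-trimethyltrideca-3,7,11-trien-1-yl]-2-[3-(tert-butyldiphenylsilyloxy)propyl]-4-hydroxy-3,4-dimethylcyclohexylidene]propanoate, via B-alkyl-9-BBN adduct 24 (not isolated)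
Conditions: 9-BBN dimer (excess), THF, rt to 45 °C; then 3 M aq. Cs2CO3; 23, PdCl2(dppf) (10 mol %), AsPh3 (10 mol %), DMF, rt
Reagents that add atoms: none
Why: 9-BBN adds across the C12=C13 vinyl group with boron at terminal C13 (the quaternary C11 neighbour and the bulk of the borane leave no alternative; the tetrasubstituted acrylate, the ester and the hindered tertiary hydroxyl do not interfere) to give primary borane 24, which is used in situ. Oxidative addition of zerovalent palladium into the C14–I bond of 23, base-assisted transfer of the primary alkyl group from boron and reductive elimination then form the C13–C14 bond; this is a B-alkyl Suzuki–Miyaura coupling, the standard sp3–sp2 fragment union. No ring is closed and no stereocentre is created: the (14E) geometry comes from the iodide with retention, and C6, C10, C11, C16 and the (2Z)-acrylate are untouched. The selectivity needed is hydroboration of the single monosubstituted alkene (secured by destroying excess 9-BBN with the aqueous base before 23, with its three trisubstituted alkenes, is added) and alkyl transfer faster than β-hydride elimination (secured by the dppf/AsPh3 catalyst and the primary alkyl group).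

Step 16
Reactants: 25 coupled methyl ester (name as in step 15)
Product: 26 (2Z)-2-[(2R,3S,4S)-3-[(3E,5R,7E)-5-(tert-butyldimethylsilyloxy)-4,8,12-trimethyltrideca-3,7,11-trien-1-yl]-2-[3-(tert-butyldiphenylsilyloxy)propyl]-4-hydroxy-3,4-dimethylcyclohexylidene]propan-1-ol
Conditions: i-Bu2AlH (4 equiv), CH2Cl2, −78 °C; aq. potassium sodium tartrate
Reagents that add atoms: none
Why: Ester reduction with i-Bu2AlH: 1,2-hydride delivery to the hindered tetrasubstituted acrylate should give the primary allylic alcohol without change of alkene geometry.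

Step 17
Reactants: 26 allylic alcohol (name as in step 16)
Product: 27 (2Z)-2-[(2R,3S,4S)-3-[(3E,5R,7E)-5-(tert-butyldimethylsilyloxy)-4,8,12-trimethyltrideca-3,7,11-trien-1-yl]-2-[3-(tert-butyldiphenylsilyloxy)propyl]-4-hydroxy-3,4-dimethylcyclohexylidene]propanal
Conditions: MnO2 (activated), CH2Cl2, rt
Reagents that add atoms: none
Why: MnO2 allylic oxidation should touch only the primary allylic alcohol (the tertiary alcohol is inert and the other carbinols are silylated) and give the (Z)-enal.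

Step 18
Reactants: 27 bis-silyl enal (name as in step 17)
Product: 28 isoiridogermanal, (2Z)-2-[(2R,3S,4S)-4-hydroxy-3-[(3E,5R,7E)-5-hydroxy-4,8,12-trimethyltrideca-3,7,11-trien-1-yl]-2-(3-hydroxypropyl)-3,4-dimethylcyclohexylidene]propanal
Conditions: TBAF, AcOH, THF, rt
Reagents that add atoms: none
Why: Fluoride-mediated cleavage of both silyl ethers, buffered with acetic acid to spare the enal and the γ-stereocentre C6, should release the target.

**Compound list**

1 | 7-methyl-1,4-dioxaspiro[4.5]decan-8-one (racemic) | CC1CC2(CCC1=O)OCCO2 | starting material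
2 | trimethyl[(7-methyl-1,4-dioxaspiro[4.5]dec-7-en-8-yl)oxy]silane | CC1=C(O[Si](C)(C)C)CCC2(C1)OCCO2 | intermediate
3 | 7-methyl-1,4-dioxaspiro[4.5]dec-6-en-8-one | CC1=CC2(CCC1=O)OCCO2 | intermediate
4 | bromomagnesium enolate of (6S)-6-[3-(tert-butyldiphenylsilyloxy)propyl]-7-methyl-1,4-dioxaspiro[4.5]dec-7-en-8-ol | CC1=C(O[Mg]Br)CCC2(OCCO2)[C@H]1CCCO[Si](c1ccccc1)(c1ccccc1)C(C)(C)C | intermediate
5 | (6S,7R)-6-[3-(tert-butyldiphenylsilyloxy)propyl]-7-(1-hydroxyethyl)-7-methyl-1,4-dioxaspiro[4.5]decan-8-one (carbinol epimers) | CC(O)[C@@]1(C)[C@H](CCCO[Si](c2ccccc2)(c2ccccc2)C(C)(C)C)C2(CCC1=O)OCCO2 | intermediate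
6 | (6S,7S)-6-[3-(tert-butyldiphenylsilyloxy)propyl]-7-ethenyl-7-methyl-1,4-dioxaspiro[4.5]decan-8-one | C=C[C@@]1(C)[C@H](CCCO[Si](c2ccccc2)(c2ccccc2)C(C)(C)C)C2(CCC1=O)OCCO2 | intermediate
7 | (6S,7S,8S)-6-[3-(tert-butyldiphenylsilyloxy)propyl]-7-ethenyl-7,8-dimethyl-1,4-dioxaspiro[4.5]decan-8-ol | C=C[C@@]1(C)[C@H](CCCO[Si](c2ccccc2)(c2ccccc2)C(C)(C)C)C2(CC[C@]1(C)O)OCCO2 | intermediate
8 | (2S,3S,4S)-2-[3-(tert-butyldiphenylsilyloxy)propyl]-3-ethenyl-4-hydroxy-3,4-dimethylcyclohexan-1-one | C=C[C@@]1(C)[C@H](CCCO[Si](c2ccccc2)(c2ccccc2)C(C)(C)C)C(=O)CC[C@]1(C)O | intermediate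
9 | (4S,5S,6S)-6-[3-(tert-butyldiphenylsilyloxy)propyl]-5-ethenyl-4-hydroxy-4,5-dimethylcyclohex-1-en-1-yl trifluoromethanesulfonate | C=C[C@@]1(C)[C@H](CCCO[Si](c2ccccc2)(c2ccccc2)C(C)(C)C)C(OS(=O)(=O)C(F)(F)F)=CC[C@]1(C)O | intermediate
10 | methyl prop-2-ynoate | C#CC(=O)OC | starting material
11 | methyl 2-(tributylstannyl)prop-2-enoate | C=C(C(=O)OC)[Sn](CCCC)(CCCC)CCCC | intermediate
12 | methyl 2-[(4S,5S,6R)-6-[3-(tert-butyldiphenylsilyloxy)propyl]-5-ethenyl-4-hydroxy-4,5-dimethylcyclohex-1-en-1-yl]prop-2-enoate | C=C[C@@]1(C)[C@H](CCCO[Si](c2ccccc2)(c2ccccc2)C(C)(C)C)C(C(=C)C(=O)OC)=CC[C@]1(C)O | intermediate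
13 | methyl (2Z)-2-[(2R,3S,4S)-2-[3-(tert-butyldiphenylsilyloxy)propyl]-3-ethenyl-4-hydroxy-3,4-dimethylcyclohexylidene]propanoate | C=C[C@@]1(C)[C@H](CCCO[Si](c2ccccc2)(c2ccccc2)C(C)(C)C)/C(=C(/C)C(=O)OC)CC[C@]1(C)O | intermediate
14 | prop-2-yn-1-ol | C#CCO | starting material
15 | dimethyl[(1E)-3-(dimethylalumanyloxy)-2-methylprop-1-en-1-yl]alumane | C[Al](C)OC/C(C)=C/[Al](C)C | intermediate
16 | (2E)-3-iodo-2-methylprop-2-en-1-ol | OC/C(C)=C/I | intermediate
17 | (2E)-3-iodo-2-methylprop-2-enal | O=C/C(C)=C/I | intermediate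
18 | (2E)-1-chloro-3,7-dimethylocta-2,6-diene (geranyl chloride) | CC(C)=CCC/C(C)=C/CCl | starting material
19 | geranylbarium chloride | CC(C)=CCC/C(C)=C/C[Ba]Cl | intermediate
20 | (1E,5E)-1-iodo-2,6,10-trimethylundeca-1,5,9-trien-3-ol (racemic) | CC(C)=CCC/C(C)=C/CC(O)/C(C)=C/I | intermediate
21 | (1E,5E)-1-iodo-2,6,10-trimethylundeca-1,5,9-trien-3-one | CC(C)=CCC/C(C)=C/CC(=O)/C(C)=C/I | intermediate
22 | (3R,1E,5E)-1-iodo-2,6,10-trimethylundeca-1,5,9-trien-3-ol | CC(C)=CCC/C(C)=C/C[C@@H](O)/C(C)=C/I | intermediate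
23 | tert-butyl{[(3R,1E,5E)-1-iodo-2,6,10-trimethylundeca-1,5,9-trien-3-yl]oxy}dimethylsilane | CC(C)=CCC/C(C)=C/C[C@@H](O[Si](C)(C)C(C)(C)C)/C(C)=C/I | intermediate
24 | B-alkyl-9-borabicyclo[3.3.1]nonane from 13 (boron on the terminal carbon of the former vinyl group) | C1CC2CCCC(C1)B2CC[C@@]1(C)[C@H](CCCO[Si](c2ccccc2)(c2ccccc2)C(C)(C)C)/C(=C(/C)C(=O)OC)CC[C@]1(C)O | intermediate
25 | methyl (2Z)-2-[(2R,3S,4S)-3-[(3E,5R,7E)-5-(tert-butyldimethylsilyloxy)-4,8,12-trimethyltrideca-3,7,11-trien-1-yl]-2-[3-(tert-butyldiphenylsilyloxy)propyl]-4-hydroxy-3,4-dimethylcyclohexylidene]propanoate | CC(C)=CCC/C(C)=C/C[C@@H](O[Si](C)(C)C(C)(C)C)/C(C)=C/CC[C@@]1(C)[C@H](CCCO[Si](c2ccccc2)(c2ccccc2)C(C)(C)C)/C(=C(/C)C(=O)OC)CC[C@]1(C)O | intermediate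
26 | (2Z)-2-[(2R,3S,4S)-3-[(3E,5R,7E)-5-(tert-butyldimethylsilyloxy)-4,8,12-trimethyltrideca-3,7,11-trien-1-yl]-2-[3-(tert-butyldiphenylsilyloxy)propyl]-4-hydroxy-3,4-dimethylcyclohexylidene]propan-1-ol | CC(C)=CCC/C(C)=C/C[C@@H](O[Si](C)(C)C(C)(C)C)/C(C)=C/CC[C@@]1(C)[C@H](CCCO[Si](c2ccccc2)(c2ccccc2)C(C)(C)C)/C(=C(/C)CO)CC[C@]1(C)O | intermediate
27 | (2Z)-2-[(2R,3S,4S)-3-[(3E,5R,7E)-5-(tert-butyldimethylsilyloxy)-4,8,12-trimethyltrideca-3,7,11-trien-1-yl]-2-[3-(tert-butyldiphenylsilyloxy)propyl]-4-hydroxy-3,4-dimethylcyclohexylidene]propanal | CC(C)=CCC/C(C)=C/C[C@@H](O[Si](C)(C)C(C)(C)C)/C(C)=C/CC[C@@]1(C)[C@H](CCCO[Si](c2ccccc2)(c2ccccc2)C(C)(C)C)/C(=C(/C)C=O)CC[C@]1(C)O | intermediate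
28 | isoiridogermanal, (2Z)-2-[(2R,3S,4S)-4-hydroxy-3-[(3E,5R,7E)-5-hydroxy-4,8,12-trimethyltrideca-3,7,11-trien-1-yl]-2-(3-hydroxypropyl)-3,4-dimethylcyclohexylidene]propanal | CC(C)=CCC/C(C)=C/C[C@@H](O)/C(C)=C/CC[C@@]1(C)[C@H](CCCO)/C(=C(/C)C=O)CC[C@]1(C)O | target

**Step count and risks**

Total step count: 18. Longest linear sequence: 11 steps (steps 1–5, 7, 8 and 15–18).

Steps most likely to fail:

1. Step 2. The conjugate addition at the β-carbon flanked by the ketal may be slow or poorly face-selective (low enantiomeric purity), or the aldol may revert during the quench. The fallback replaces catalyst control by an auxiliary in the substrate; it sets out from 3 and comes back at 8. Acid-catalysed ketal exchange of 3 with (R,R)-hydrobenzoin (PPTS, benzene, reflux; the antipodal diol is used if the sense of induction demands it) should give the hydrobenzoin-ketal enone F1. Addition of the same Grignard reagent with achiral CuBr·SMe2 and trapping with acetaldehyde, now steered by the C2-symmetric ketal, should give the aldol adduct F2. Martin sulfurane then gives the vinyl ketone F3 and MeCeCl2 the tertiary alcohol F4, whose acid work-up releases the diol and returns 8.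

2. Step 8 (and the diene of step 7 that feeds it). Complexation of the hindered s-cis diene may be slow, so that Diels–Alder dimerisation of 12 or over-reduction competes. The fallback builds the same alkene from an enolate of fixed geometry; it sets out from 9 and comes back at 13. Stille coupling of 9 with tributyl(1-ethoxyvinyl)stannane (Pd(PPh3)4, LiCl, THF, reflux) should give the enol ether F5, hydrolysed by dilute aqueous HCl to the methyl enone F6. Conjugate reduction of the s-trans enone with LiBH(s-Bu)3 at −78 °C and trapping of the enolate with PhNTf2 should give the (Z)-enol triflate F7 (oxygen cis to C6). Palladium-catalysed methoxycarbonylation (Pd(OAc)2, dppf, CO, MeOH, Et3N, DMF) then gives 13.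

3. Step 3. The neopentyl-type alkoxysulfonium may ionise and suffer a 1,2-shift, or the β-hydroxy ketone may cleave by retro-aldol reaction. The fallback swaps dehydration for a reductive β-elimination; it sets out from 3 and comes back at 6. The magnesium enolate 4 is trapped with (phenylselanyl)acetaldehyde instead of acetaldehyde to give the β-hydroxy selenide F8. MsCl and Et3N (CH2Cl2, 0 °C) then trigger anti-elimination of the selanyl and hydroxyl groups through the seleniranium ion and should give 6.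

Further compounds
F1 | step 2 | (2R,3R)-7-methyl-2,3-diphenyl-1,4-dioxaspiro[4.5]dec-6-en-8-one | CC1=CC2(CCC1=O)O[C@H](c1ccccc1)[C@@H](c1ccccc1)O2
F2 | step 2 | (2R,3R,6S,7R)-6-[3-(tert-butyldiphenylsilyloxy)propyl]-7-(1-hydroxyethyl)-7-methyl-2,3-diphenyl-1,4-dioxaspiro[4.5]decan-8-one | CC(O)[C@@]1(C)[C@H](CCCO[Si](c2ccccc2)(c2ccccc2)C(C)(C)C)C2(CCC1=O)O[C@H](c1ccccc1)[C@@H](c1ccccc1)O2
F3 | step 2 | (2R,3R,6S,7S)-6-[3-(tert-butyldiphenylsilyloxy)propyl]-7-ethenyl-7-methyl-2,3-diphenyl-1,4-dioxaspiro[4.5]decan-8-one | C=C[C@@]1(C)[C@H](CCCO[Si](c2ccccc2)(c2ccccc2)C(C)(C)C)C2(CCC1=O)O[C@H](c1ccccc1)[C@@H](c1ccccc1)O2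
F4 | step 2 | (2R,3R,6S,7S,8S)-6-[3-(tert-butyldiphenylsilyloxy)propyl]-7-ethenyl-7,8-dimethyl-2,3-diphenyl-1,4-dioxaspiro[4.5]decan-8-ol | C=C[C@@]1(C)[C@H](CCCO[Si](c2ccccc2)(c2ccccc2)C(C)(C)C)C2(CC[C@]1(C)O)O[C@H](c1ccccc1)[C@@H](c1ccccc1)O2
F5 | step 8 | (1S,2S,3R)-3-[3-(tert-butyldiphenylsilyloxy)propyl]-2-ethenyl-4-(1-ethoxyethenyl)-1,2-dimethylcyclohex-4-en-1-ol | C=C[C@@]1(C)[C@H](CCCO[Si](c2ccccc2)(c2ccccc2)C(C)(C)C)C(C(=C)OCC)=CC[C@]1(C)O
F6 | step 8 | 1-[(4S,5S,6S)-6-[3-(tert-butyldiphenylsilyloxy)propyl]-5-ethenyl-4-hydroxy-4,5-dimethylcyclohex-1-en-1-yl]ethan-1-one | C=C[C@@]1(C)[C@H](CCCO[Si](c2ccccc2)(c2ccccc2)C(C)(C)C)C(C(C)=O)=CC[C@]1(C)O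
F7 | step 8 | (1Z)-1-[(2R,3S,4S)-2-[3-(tert-butyldiphenylsilyloxy)propyl]-3-ethenyl-4-hydroxy-3,4-dimethylcyclohexylidene]ethyl trifluoromethanesulfonate | C=C[C@@]1(C)[C@H](CCCO[Si](c2ccccc2)(c2ccccc2)C(C)(C)C)/C(=C(/C)OS(=O)(=O)C(F)(F)F)CC[C@]1(C)O
F8 | step 3 | (6S,7R)-6-[3-(tert-butyldiphenylsilyloxy)propyl]-7-[1-hydroxy-2-(phenylselanyl)ethyl]-7-methyl-1,4-dioxaspiro[4.5]decan-8-one | OC(C[Se]c1ccccc1)[C@@]1(C)[C@H](CCCO[Si](c2ccccc2)(c2ccccc2)C(C)(C)C)C2(CCC1=O)OCCO2
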